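The easy step is to lay a ruler along the late readings of the ash run, where c(L) climbs straight.

| flask | E | G | time |
|---|---|---|---|
| elm | 0.800 M | 0.0240 M |  |
| alder | 0.400 M | 0.0240 M |  |
| ash | 1.60 M | 0.0240 M |  |
| birch | 0.400 M | 0.0480 M | 23 min |

| run | time / min | [L] / M |
|---|---|---|
| elm run | 2.9 | 0.0228 |
| elm run | 5.8 | 0.0597 |
| elm run | 8.6 | 0.1080 |
| elm run | 12 | 0.1636 |
| elm run | 14 | 0.1898 |
| elm run | 17 | 0.2385 |
| elm run | 20 | 0.2850 |
| elm run | 23 | 0.3337 |
| alder run | 2.9 | 0.0202 |
| alder run | 5.8 | 0.0568 |
| alder run | 8.6 | 0.0998 |
| alder run | 12 | 0.1428 |
| alder run | 14 | 0.1786 |
| alder run | 17 | 0.2154 |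
| alder run | 20 | 0.2518 |
| alder run | 23 | 0.2891 |
| ash run | 2.9 | 0.0215 |
| ash run | 5.8 | 0.0651 |
| ash run | 8.6 | 0.1112 |
| ash run | 12 | 0.1664 |
| ash run | 14 | 0.1990 |
| ash run | 17 | 0.2499 |
| ash run | 20 | 0.2954 |
| ash run | 23 | 0.3473 |

(each reading ± 0.002 M)

- Overall: E -> L, with G as catalyst.
- Constant volume, constant temperature.
- What is held in complexes is read along with the free species.
- An order is taken over about fifteen percent of the charge, up and down.

- apparent order in [E] of the starting rate, round the charge of the elm run (the rate where two percent of its E have turned into L) (one fixed amount of L, the same in the runs compared)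
- the alder run starts with 0.400 M less of E than the elm run, and with no L. Compared where both hold the same amount of E, once fifteen percent of what the alder run was charged with has turned into L, is the alder run faster, slower or alike (within a tenth)?
- L in the birch run at 23 min, as a share of the E charged
- which of these the readings show (nothing beyond the main steps / the catalyst wakes slowly / an uncatalysed path runs beside / the substrate kills the catalyst)

For the birch run I need three numbers, and I take them by weight. The first is the running rate. Ash gains 0.0164 M/min between 12 min and 23 min. Birch holds twice the G, and I take the rate to follow G, so birch runs at 0.0329 M/min and needs 12.2 min for its charge. This number matters: at the unscaled 0.0164 M/min the same charge takes 24.3 min, longer than the 23 min on offer.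

The second is the fall at low c(E). Alder, charged with 0.400 M, gains 0.0133 M/min over the same times, less than ash. Scaled to the G of birch, that slower rate needs 15.0 min.

The third matters least. The straight line of ash, run back, meets zero c(L) at 1.88 min. I call this the waking time: the lifetime of the sleeping catalyst, which is the induction period of the curve. The asked time holds 12.2 waking times. As a rough estimate, a straight line at the slower rate, after its delay, reaches the birch charge at 16.9 min. The real rate falls below that line as c(E) falls, so this is no end time. Still, the delay is shorter than the 6.12 min of margin, so I expect birch close to finished at 23 min, though not complete.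

The forecast says 0.04, alike, 99.6% and the catalyst wakes slowly, noting that “All three runs show this same lag”.

The flask gives 0.044, alike, 98.5% and the catalyst wakes slowly.

    Zo + E ⇌ GE, settled at all times (20.20 /M)
    GE → L + Zo (0.7080 /min)
    G → Zo (0.5112 /min)

The slow conversion of G into Zo holds the apparent order in G at 0.69: the simulated run with that slowness taken away gives 1.0. Alder reaches the compared point close to 5.8 min, which is 2.96 lifetimes of G in the step G → Zo, so a share 0.948 of its catalyst is awake, and the simulated ratio of alder to elm is 0.95. In ash, a quarter of the charge at 0.0164 M/min plus the waking time comes to 26.2 min, and the simulated time is 26.3 min.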